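Numbering used throughout: 1 5-methoxyresorcinol; 2 bis-MOM ether; 3 aryllithium; 4 ring A aldehyde; 5 p-toluenesulfonamide; 6 N-tosyl imine; 7 silyloxy diene; 8 cycloadduct; 9 dihydropyridone; 10 enolate; 11 enol triflate; 12 N-tosylpiperidine; 13 free piperidine; 14 N-Boc piperidine; 15 aryl bromide; 16 N-methoxy-N-methylacetamide; 17 aryllithium; 18 aryl methyl ketone; 19 methyl benzoate; 20 1,3-diketone; 21 deprotected diketone; 22 target.

## Analysis of the target

Target 22 is a flavone: benzo ring A is fused to the 4-pyranone ring C, which carries phenyl ring B on C2, and ring A bears a methoxy group on C5, a free hydroxyl on C7 and, on C8, a piperidine attached through C2'. C2' is the only stereocentre; it has the R configuration, is benzylic and is bonded to N1', C3', C8 and H, so only an absolute sense has to be controlled and no relative one. C8 lies between the oxygen-bearing carbons C7 and C8a and para to the C5 methoxy group, so C2' sits in a crowded pocket on a very electron-rich ring. The C2'–N1' bond can therefore ionise under strong acid or heat (benzylic cation or ortho-quinone methide), which would racemise C2' or open the piperidine. The enone of ring C does not survive dissolving-metal or hydride conditions, so every reductive operation has to precede closure of ring C, and the C5 methyl ether must not meet hard Lewis acids. The difficulties are thus the enantioselective construction of a hindered, aryl-substituted amine stereocentre and the regiochemistry of ring A. The second is removed by symmetry: seen from C8, ring A is symmetric until ring C is closed (C7–O and C8a–O are equivalent, as are C6 and C4a), so a 2,6-dioxygenated 4-methoxyphenyl unit carries no regiochemical question. The first is answered by the feature on which the plan rests: because C2' is bonded to both N1' and C3', the piperidine can be read as the adduct of a two-atom C=N unit (N1' and C2') and a four-carbon diene running from C3' to C6'.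

## Retrosynthetic reasoning

Ring C, bond O1–C2. Target 22 is opened at O1–C2 to the phenolic 1,3-diketone 21 and its protected form 20. Only the hydroxyl ortho to the acyl group can close, so the position of the acyl group alone decides which of the two formerly equivalent oxygens becomes O1. The forward step merges cyclodehydration with removal of both acetals and the carbamate, and it has to do so without ionising the C2'–N1' bond.

Bond C2–C3. Diketone 20 is cut between C3 and the benzoyl carbon into methyl ketone 18 and ester 19. This brings ring B and C2 in as one commercial piece. The ketone has a single enolisable site and the ester none, so the crossed Claisen condensation has only one course.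

Bond C4–C4a. Ketone 18 is cut at the aryl–acyl bond to aryllithium 17 and amide 16; 17 comes from bromide 15, and 15 from carbamate 14 by electrophilic bromination. The two open ring positions of 14 are equivalent, so the halogen can enter only one kind of site. Halogen–lithium exchange is preferred to a Friedel–Crafts acylation, whose Lewis acid would strip the acetals and the carbamate and could ionise the benzylic C–N bond. It is also preferred to direct ring lithiation, which would compete with deprotonation of C2'–H next to the carbamate.

Nitrogen protecting group. Carbamate 14 goes back through amine 13 to sulfonamide 12. The sulfonyl group is needed to activate the imine in the ring-forming step, but its reductive removal is not compatible with the enone of ring C. It is therefore exchanged, while the molecule holds no carbonyl group, for a carbamate that leaves in the last step together with the acetals.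

C4' oxygen and C5'=C6' alkene. Sulfonamide 12 goes back through enol triflate 11 and enolate 10 to dihydropyridone 9. A thioketal and desulfurisation sequence was set aside for two reasons. The Lewis acid and thiol that form a thioketal also cleave aryl acetals. The saturated ring ketone that such a sequence passes through has an acidic C3'–H next to the sulfonamide-bearing C2', so it can open by β-elimination and racemise. Instead, conjugate reduction gives the enolate on the C5' side only; it is trapped as the enol triflate and removed by hydrogenolysis, so C3' is never enolised.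

Bonds C2'–C3' and N1'–C6' (key disconnection). Dihydropyridone 9 is cut through cycloadduct 8 into imine 6 and diene 7. No other cut of the piperidine creates the ring, two skeletal bonds and the stereocentre together in one catalytic operation starting from an aldehyde. The price is a carbonyl at C4' and a C5'=C6' double bond that have to be taken out afterwards, as described above. The forward reaction has to distinguish the two faces of a hindered, electron-rich C=N bond.

Ring A fragment. Imine 6 is cut at C=N into aldehyde 4 and sulfonamide 5. Aldehyde 4 is cut at the C8–C2' bond to aryllithium 3, formed from bis-acetal 2 by metalation at the carbon between the two acetal oxygens, and 2 comes from 5-methoxyresorcinol 1. The directing acetals thus place the future C2' at C8 and later protect the phenols.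

## Alternatives that were turned down

Alternative 1: Ring A is taken apart at C8–C8a, C6–C7 and C4a–C8a. In the forward sense 3-methoxycyclobut-2-en-1-one A2 would be heated with the silyl ynol ether A3, itself derived from (R)-piperidine-2-carboxylic acid A4. Electrocyclic opening to a vinylketene, [2+2] addition to the alkyne, 4π opening and 6π closure would deliver the phenol A1.
- For: the stereocentre is bought with A4 and no enantioselective step is needed; on that point it is stronger than the chosen route. The two oxygens flanking C8 also emerge differentiated.
- Against: that differentiation buys nothing here, because those oxygens are equivalent until ring C is closed. Three C–C bonds are spent on an aromatic ring that is commercial as 1. Reaching A3 needs a multistep, strongly basic homologation of an ester derived from A4, in which the α-stereocentre of A4, now the only source of chirality, can epimerise. A2 is a sensitive reagent that has to be prepared. After A1 the whole flavone annulation and a silyl removal still remain.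
- Comparison: it is longer, and the chirality it offers for free is put at risk on the way from A4 to A3. The chosen route offers a purchased ring A and a catalytic step whose selectivity can be tuned through the ligand.

Alternative 2: The piperidine is cut at N1'–C2' and N1'–C6'. An (R)-selective ω-transaminase with its cofactor and a sacrificial amine donor would aminate the ω-chloro ketone A6, and the new amine would displace chloride (6-exo-tet) to give A5, which is the same compound as 13.
- For: on step economy it is clearly stronger. Acylation of aryllithium 3 and one enzymatic step would reach 13 in three to four steps from 1, against seven. It also needs no nitrogen protecting group and no metal.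
- Against: the carbonyl of A6 is flanked by two ortho acetal groups, so it is twisted out of conjugation and shielded on both faces. The enzyme would have to take a 2,4,6-trisubstituted aryl group into its large pocket, and nothing in the structure allows that to be predicted. The electron-rich aryl ketone is also a reluctant amine acceptor, and the lipophilic chloro ketone A6 must survive aqueous buffer.
- Comparison: the advantage rests wholly on enzyme acceptance, which can be changed only by screening or protein engineering. The chosen route costs about four more steps, but its Lewis acid, ligand and sulfonyl group can each be varied on mechanistic grounds.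

Alternative 3: The ring is cut at C4'=C5'. Diene carbamate A8 would undergo ring-closing metathesis under second-generation Grubbs catalyst, expelling a two-carbon olefin, to deliver the tetrahydropyridine A7.
- For: ring-closing metathesis to a six-membered ring is more predictable than the cycloaddition. A7 already carries the carbamate and needs only hydrogenation to reach 14, so no ketone removal and no sulfonamide cleavage arise. On both points it is stronger.
- Against: the metathesis creates no stereocentre. C2' must be set earlier by asymmetric allylation of an imine of aldehyde 4, usually with a stoichiometric auxiliary, so the face-selectivity problem at the hindered C=N bond is unchanged. Auxiliary removal, carbamate formation and N-allylation of a nitrogen buried beside a di-ortho-substituted aryl group then follow on the way to A8. That is about seven steps from 4 to 14, against five.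
- Comparison: its steps are individually safer but more numerous and use stoichiometric chirality. The chosen route forms the ring, two bonds and the stereocentre in one catalytic event.

Key step: step 4

Assumption: the sense of induction of the copper–bisphosphine catalyst on imine 6 cannot be derived from structure alone; Tol-BINAP is to be used as whichever enantiomer favours the (R) product in a trial run.

## Route

Step 1
Reactants: 1 5-methoxyresorcinol
Product: 2 1-methoxy-3,5-bis(methoxymethoxy)benzene
Conditions: NaH, MOMCl, DMF, 0 °C → rt
Reagents that add atoms: chloromethyl methyl ether, COCCl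
Why: Double Williamson-type O-alkylation of the two phenoxides by the reactive α-chloro ether should give the bis-acetal; the acetals serve as protecting groups and as directing groups for step 2.

Step 2
Reactants: 2 1-methoxy-3,5-bis(methoxymethoxy)benzene
Product: 4 4-methoxy-2,6-bis(methoxymethoxy)benzaldehyde, via aryllithium 3 (not isolated)
Conditions: n-BuLi, TMEDA, THF, 0 °C; then DMF, 0 °C → rt; aq. NH4Cl
Reagents that add atoms: N,N-dimethylformamide, CN(C)C=O
Why: Directed ortho-metalation should occur at the carbon flanked by the two chelating acetal groups, which outrank the methoxy group as directors; formylation of the aryllithium with the formamide then places the future C2' on C8.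

Step 3
Reactants: 4 4-methoxy-2,6-bis(methoxymethoxy)benzaldehyde; 5 p-toluenesulfonamide
Product: 6 N-[(E)-[4-methoxy-2,6-bis(methoxymethoxy)phenyl]methylidene]-4-methylbenzenesulfonamide
Conditions: Ti(OEt)4, THF, reflux
Reagents that add atoms: none
Why: Lewis acid-mediated condensation; Ti(OEt)4 activates the hindered, electron-rich aldehyde and consumes the water formed, and the di-ortho-substituted aryl group allows only the E imine.

Step 4
Reactants: 6 N-[(E)-[4-methoxy-2,6-bis(methoxymethoxy)phenyl]methylidene]-4-methylbenzenesulfonamide; 7 (E)-1-methoxy-3-(trimethylsilyloxy)buta-1,3-diene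
Product: 9 (2R)-2-[4-methoxy-2,6-bis(methoxymethoxy)phenyl]-1-(4-methylbenzenesulfonyl)-2,3-dihydropyridin-4(1H)-one, via silyl enol ether cycloadduct 8 (not isolated)
Conditions: Cu(CH3CN)4PF6 (10 mol %), Tol-BINAP (11 mol %, of the handedness that delivers the (2R) product), 4 Å MS, CH2Cl2, −20 °C → rt; then CF3CO2H (cat.), wet CH2Cl2, 0 °C, 15 min; aq. NaHCO3
Reagents that add atoms: none
Why: The cationic monovalent copper–bisphosphine complex binds imine 6 through nitrogen and one sulfonyl oxygen; the nucleophilic CH2 terminus of diene 7 then attacks the imine carbon (C2'–C3') and nitrogen closes onto the methoxy-bearing carbon (N1'–C6'), either in one asynchronous [4+2] event or as a Mukaiyama–Mannich addition followed by aza-Michael closure, to give 8. Brief cold acid removes the silyl group and eliminates the methoxy group of the N,O-acetal to give the vinylogous sulfonamide 9. The closest known reaction type is the Lewis acid-catalysed enantioselective aza-Diels–Alder reaction of N-sulfonyl aldimines with 1-methoxy-3-silyloxy dienes. The piperidine ring closes in a suprafacial six-membered [4+2] mode, which is 6-endo-trig in the stepwise limit. C2' is the only stereocentre that survives and is set under catalyst control: the C2-symmetric bisphosphine leaves one enantioface of the copper-bound imine open to the diene. The step needs enantioface selectivity and the regiochemistry that puts the carbonyl at C4'; the diene polarity fixes the latter, and the former relies on two-point binding of the sulfonyl imine and on its single E geometry. The acid treatment is short and cold because the C2'–N1' bond is benzylic to a trioxygenated ring.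

Step 5
Reactants: 9 (2R)-2-[4-methoxy-2,6-bis(methoxymethoxy)phenyl]-1-(4-methylbenzenesulfonyl)-2,3-dihydropyridin-4(1H)-one
Product: 11 (2R)-2-[4-methoxy-2,6-bis(methoxymethoxy)phenyl]-1-(4-methylbenzenesulfonyl)-1,2,3,6-tetrahydropyridin-4-yl trifluoromethanesulfonate, via lithium enolate 10 (not isolated)
Conditions: LiBH(s-Bu)3, THF, −78 °C; then N-(5-chloropyridin-2-yl)bis(trifluoromethanesulfonyl)imide, −78 °C → rt; aq. NH4Cl
Reagents that add atoms: N-(5-chloropyridin-2-yl)-1,1,1-trifluoro-N-(trifluoromethanesulfonyl)methanesulfonamide (Comins' reagent), FC(F)(F)S(=O)(=O)N(c1ccc(Cl)cn1)S(=O)(=O)C(F)(F)F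
Why: The bulky borohydride should add hydride 1,4 to the vinylogous sulfonamide (conjugate reduction) and give the C4'–C5' enolate only, which is O-triflated in the same flask. C3' is never enolised, so the β-elimination that would break the C2'–N1' bond and racemise C2' has no opening.

Step 6
Reactants: 11 (2R)-2-[4-methoxy-2,6-bis(methoxymethoxy)phenyl]-1-(4-methylbenzenesulfonyl)-1,2,3,6-tetrahydropyridin-4-yl trifluoromethanesulfonate
Product: 12 (2R)-2-[4-methoxy-2,6-bis(methoxymethoxy)phenyl]-1-(4-methylbenzenesulfonyl)piperidine
Conditions: H2 (1 atm), 5% Pt/C, Li2CO3, EtOAc, rt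
Reagents that add atoms: none
Why: Heterogeneous hydrogenolysis of the enol triflate C–O bond together with saturation of the alkene should remove the C4' oxygen and the unsaturation in one operation. Li2CO3 buffers the sulfonic acid released, so the acetals and the benzylic C–N bond see no acid.

Step 7
Reactants: 12 (2R)-2-[4-methoxy-2,6-bis(methoxymethoxy)phenyl]-1-(4-methylbenzenesulfonyl)piperidine
Product: 14 tert-butyl (2R)-2-[4-methoxy-2,6-bis(methoxymethoxy)phenyl]piperidine-1-carboxylate, via free amine 13 (not isolated)
Conditions: NaC10H8 (sodium naphthalenide), DME, −78 °C; then H2O, Boc2O, THF, → rt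
Reagents that add atoms: di-tert-butyl dicarbonate, CC(C)(C)OC(=O)OC(=O)OC(C)(C)C
Why: Single-electron reduction should cleave the N–S bond of the sulfonamide while the molecule holds no carbonyl group and the electron-rich arene resists reduction. The amine is acylated in the same flask to a carbamate that later falls with the acetals; C2' is not involved.

Step 8
Reactants: 14 tert-butyl (2R)-2-[4-methoxy-2,6-bis(methoxymethoxy)phenyl]piperidine-1-carboxylate
Product: 15 tert-butyl (2R)-2-[3-bromo-4-methoxy-2,6-bis(methoxymethoxy)phenyl]piperidine-1-carboxylate
Conditions: NBS (1.0 equiv), MeCN, −20 → 0 °C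
Reagents that add atoms: N-bromosuccinimide, O=C1CCC(=O)N1Br
Why: Electrophilic aromatic bromination should occur at one of the two equivalent open ring positions, each activated by three oxygens, so no regiochemical choice arises; one equivalent at low temperature limits dibromination.

Step 9
Reactants: 15 tert-butyl (2R)-2-[3-bromo-4-methoxy-2,6-bis(methoxymethoxy)phenyl]piperidine-1-carboxylate; 16 N-methoxy-N-methylacetamide
Product: 18 tert-butyl (2R)-2-[3-acetyl-4-methoxy-2,6-bis(methoxymethoxy)phenyl]piperidine-1-carboxylate, via aryllithium 17 (not isolated)
Conditions: n-BuLi, THF, −78 °C, 10 min; then 16, −78 → 0 °C; aq. NH4Cl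
Reagents that add atoms: none
Why: Bromine–lithium exchange at −78 °C should outrun deprotonation of C2'–H next to the carbamate. The Weinreb ketone synthesis then stops at the ketone through the chelated tetrahedral intermediate and forms the C4–C4a bond.

Step 10
Reactants: 18 tert-butyl (2R)-2-[3-acetyl-4-methoxy-2,6-bis(methoxymethoxy)phenyl]piperidine-1-carboxylate; 19 methyl benzoate
Product: 20 tert-butyl (2R)-2-[4-methoxy-2,6-bis(methoxymethoxy)-3-(3-oxo-3-phenylpropanoyl)phenyl]piperidine-1-carboxylate
Conditions: NaH, THF, 60 °C; aq. NH4Cl
Reagents that add atoms: none
Why: Crossed Claisen condensation: the ketone has one enolisable position and the ester none, and formation of the diketonate should drive the reaction.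

Step 11
Reactants: 20 tert-butyl (2R)-2-[4-methoxy-2,6-bis(methoxymethoxy)-3-(3-oxo-3-phenylpropanoyl)phenyl]piperidine-1-carboxylate
Product: 22 7-hydroxy-5-methoxy-2-phenyl-8-[(2R)-piperidin-2-yl]-4H-chromen-4-one, via deprotected diketone 21 (not isolated)
Conditions: HCl (3 M in MeOH), 40 °C; then aq. NaHCO3 to pH 8
Reagents that add atoms: none
Why: Acid methanolysis should remove both acetals and the carbamate; the one hydroxyl ortho to the acyl group then adds to the benzoyl carbonyl and the hemiketal dehydrates to the 4-pyranone, as in the closing stage of a Baker–Venkataraman flavone synthesis. The acyl group already deactivates ring A and the nitrogen is protonated, which should protect the C2'–N1' bond and the configuration at C2'.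

## Compound list

1 | 5-methoxyresorcinol | COc1cc(O)cc(O)c1 | starting material
2 | 1-methoxy-3,5-bis(methoxymethoxy)benzene | COCOc1cc(OC)cc(OCOC)c1 | intermediate
3 | [4-methoxy-2,6-bis(methoxymethoxy)phenyl]lithium | [Li]c1c(OCOC)cc(OC)cc1OCOC | intermediate (not isolated)
4 | 4-methoxy-2,6-bis(methoxymethoxy)benzaldehyde | COCOc1cc(OC)cc(OCOC)c1C=O | intermediate
5 | p-toluenesulfonamide | Cc1ccc(cc1)S(N)(=O)=O | starting material
6 | N-[(E)-[4-methoxy-2,6-bis(methoxymethoxy)phenyl]methylidene]-4-methylbenzenesulfonamide | Cc1ccc(cc1)S(=O)(=O)/N=C/c1c(OCOC)cc(OC)cc1OCOC | intermediate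
7 | (E)-1-methoxy-3-(trimethylsilyloxy)buta-1,3-diene | CO/C=C/C(=C)O[Si](C)(C)C | starting material
8 | (2R)-6-methoxy-2-[4-methoxy-2,6-bis(methoxymethoxy)phenyl]-1-(4-methylbenzenesulfonyl)-4-(trimethylsilyloxy)-1,2,3,6-tetrahydropyridine (C6 epimers) | COCOc1cc(OC)cc(OCOC)c1[C@H]1CC(O[Si](C)(C)C)=CC(OC)N1S(=O)(=O)c1ccc(C)cc1 | intermediate (not isolated)
9 | (2R)-2-[4-methoxy-2,6-bis(methoxymethoxy)phenyl]-1-(4-methylbenzenesulfonyl)-2,3-dihydropyridin-4(1H)-one | COCOc1cc(OC)cc(OCOC)c1[C@H]1CC(=O)C=CN1S(=O)(=O)c1ccc(C)cc1 | intermediate
10 | lithium (2R)-2-[4-methoxy-2,6-bis(methoxymethoxy)phenyl]-1-(4-methylbenzenesulfonyl)-1,2,3,6-tetrahydropyridin-4-olate | COCOc1cc(OC)cc(OCOC)c1[C@H]1CC([O-])=CCN1S(=O)(=O)c1ccc(C)cc1.[Li+] | intermediate (not isolated)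
11 | (2R)-2-[4-methoxy-2,6-bis(methoxymethoxy)phenyl]-1-(4-methylbenzenesulfonyl)-1,2,3,6-tetrahydropyridin-4-yl trifluoromethanesulfonate | COCOc1cc(OC)cc(OCOC)c1[C@H]1CC(OS(=O)(=O)C(F)(F)F)=CCN1S(=O)(=O)c1ccc(C)cc1 | intermediate
12 | (2R)-2-[4-methoxy-2,6-bis(methoxymethoxy)phenyl]-1-(4-methylbenzenesulfonyl)piperidine | COCOc1cc(OC)cc(OCOC)c1[C@H]1CCCCN1S(=O)(=O)c1ccc(C)cc1 | intermediate
13 | (2R)-2-[4-methoxy-2,6-bis(methoxymethoxy)phenyl]piperidine | COCOc1cc(OC)cc(OCOC)c1[C@H]1CCCCN1 | intermediate (not isolated)
14 | tert-butyl (2R)-2-[4-methoxy-2,6-bis(methoxymethoxy)phenyl]piperidine-1-carboxylate | COCOc1cc(OC)cc(OCOC)c1[C@H]1CCCCN1C(=O)OC(C)(C)C | intermediate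
15 | tert-butyl (2R)-2-[3-bromo-4-methoxy-2,6-bis(methoxymethoxy)phenyl]piperidine-1-carboxylate | COCOc1cc(OC)c(Br)c(OCOC)c1[C@H]1CCCCN1C(=O)OC(C)(C)C | intermediate
16 | N-methoxy-N-methylacetamide | CON(C)C(C)=O | starting material
17 | tert-butyl (2R)-2-[3-lithio-4-methoxy-2,6-bis(methoxymethoxy)phenyl]piperidine-1-carboxylate | COCOc1cc(OC)c([Li])c(OCOC)c1[C@H]1CCCCN1C(=O)OC(C)(C)C | intermediate (not isolated)
18 | tert-butyl (2R)-2-[3-acetyl-4-methoxy-2,6-bis(methoxymethoxy)phenyl]piperidine-1-carboxylate | COCOc1cc(OC)c(C(C)=O)c(OCOC)c1[C@H]1CCCCN1C(=O)OC(C)(C)C | intermediate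
19 | methyl benzoate | COC(=O)c1ccccc1 | starting material
20 | tert-butyl (2R)-2-[4-methoxy-2,6-bis(methoxymethoxy)-3-(3-oxo-3-phenylpropanoyl)phenyl]piperidine-1-carboxylate | COCOc1cc(OC)c(C(=O)CC(=O)c2ccccc2)c(OCOC)c1[C@H]1CCCCN1C(=O)OC(C)(C)C | intermediate
21 | 1-{2,4-dihydroxy-6-methoxy-3-[(2R)-piperidin-2-yl]phenyl}-3-phenylpropane-1,3-dione | COc1cc(O)c([C@H]2CCCCN2)c(O)c1C(=O)CC(=O)c1ccccc1 | intermediate (not isolated)
22 | 7-hydroxy-5-methoxy-2-phenyl-8-[(2R)-piperidin-2-yl]-4H-chromen-4-one | COc1cc(O)c([C@H]2CCCCN2)c2oc(-c3ccccc3)cc(=O)c12 | target

## Step count and least certain steps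

Total: 11 steps. Longest linear sequence: 11 steps, from 1 to 22; compounds 5, 7, 16 and 19 are purchased.

Step 4 (key step). The cycloaddition may be slow or stall, because three oxygen donors and two ortho substituents make imine 6 a weak and hindered electrophile. Enantioselectivity may erode, because the acetal oxygens compete with the sulfonyl oxygen for copper or because an achiral silyl-cation background path competes. Over-long acid work-up may ionise the C2'–N1' bond. The fallback is an auxiliary-controlled, stepwise version of the same two bond formations, setting out from aldehyde 4. Condensation with (S)-2-methylpropane-2-sulfinamide and Ti(OEt)4 should give the sulfinyl imine F1. The lithium enolate of (E)-4-methoxybut-3-en-2-one (LiN(SiMe3)2, THF, −78 °C) should add to it through a closed chair transition state and give the Mannich adduct F2, which forms the C2'–C3' bond. Brief HCl in methanol at 0 °C removes the sulfinyl group, and the freed amine closes onto the β-methoxy enone by addition–elimination (N1'–C6' bond) to give the NH dihydropyridone F3. Deprotonation (LiN(SiMe3)2, THF, −78 °C) and p-toluenesulfonyl chloride bring the route back at 9. The (S) auxiliary is the enantiomer that the closed-transition-state model assigns to the (R) amine; its antipode would be taken if a trial shows the opposite sense.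

Step 11. Warm acid may partly racemise or open the piperidine by ionisation of the benzylic C2'–N1' bond, or the cyclodehydration may stop short. The fallback is a staged, chemoselective deprotection in place of one global acid step, setting out from 20. NaHSO4·SiO2 in CH2Cl2 at rt should remove only the two aryl acetals and give the phenolic diketone F10 with the carbamate intact. Catalytic p-toluenesulfonic acid in toluene at 50 °C should close ring C to the N-Boc flavone F11, whose ring A is deactivated by the C4 carbonyl. Trifluoroacetic acid in CH2Cl2 at 0 °C followed by neutralisation then gives 22.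

Step 7. Cleavage of the hindered sulfonamide may be incomplete, or electron transfer may cut the benzylic C2'–N1' bond instead of the N–S bond. The fallback is a fluoride-labile sulfonyl group chosen at the imine stage, setting out from aldehyde 4. Condensation with 2-(trimethylsilyl)ethanesulfonamide and Ti(OEt)4 should give the imine F5. The copper-catalysed cycloaddition and work-up of step 4 should give the dihydropyridone F6, the conditions of step 5 the enol triflate F7, and those of step 6 the sulfonyl piperidine F8. CsF in DMF at 95 °C then releases the sulfonyl group by fragmentation and gives amine 13, where the route is rejoined before the carbamate formation to 14.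

Step 9. Proton transfer may win over acyl transfer: deprotonation of C2'–H by the alkyllithium, or enolisation of amide 16 by the hindered aryllithium 17, would return the debrominated arene. The fallback is a cross-coupling in place of the organolithium, setting out from bromide 15. Stille coupling with tributyl(1-ethoxyvinyl)stannane (Pd2(dba)3, P(t-Bu)3, CsF, dioxane, 100 °C, a zerovalent palladium catalyst) should give the enol ether F9. Mild hydrolysis with aqueous oxalic acid in THF at rt unmasks the acetyl group and returns the route at 18.

Step 6. The triflate may be lost by S–O cleavage, which would leave the ring ketone, or the reduction may stop at a partly saturated stage. The fallback is a homogeneous hydride transfer followed by alkene hydrogenation, setting out from 11. Pd(OAc)2, PPh3, Et3N and HCO2H in DMF at 60 °C (oxidative addition to zerovalent palladium, formate decarboxylation, reductive elimination) should give the alkene F4. H2 over 5% Pt/C in EtOAc then saturates it and returns the route at 12.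

## Further compounds

F1 | step 4 | (S)-N-[(E)-[4-methoxy-2,6-bis(methoxymethoxy)phenyl]methylidene]-2-methylpropane-2-sulfinamide | CC(C)(C)[S@](=O)/N=C/c1c(OCOC)cc(OC)cc1OCOC
F2 | step 4 | (S)-N-[(1R,4E)-5-methoxy-1-[4-methoxy-2,6-bis(methoxymethoxy)phenyl]-3-oxopent-4-en-1-yl]-2-methylpropane-2-sulfinamide | CC(C)(C)[S@](=O)N[C@H](CC(=O)/C=C/OC)c1c(OCOC)cc(OC)cc1OCOC
F3 | step 4 | (2R)-2-[4-methoxy-2,6-bis(methoxymethoxy)phenyl]-2,3-dihydropyridin-4(1H)-one | COCOc1cc(OC)cc(OCOC)c1[C@H]1CC(=O)C=CN1
F4 | step 6 | (2R)-2-[4-methoxy-2,6-bis(methoxymethoxy)phenyl]-1-(4-methylbenzenesulfonyl)-1,2,3,6-tetrahydropyridine | COCOc1cc(OC)cc(OCOC)c1[C@H]1CC=CCN1S(=O)(=O)c1ccc(C)cc1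
F5 | step 7 | N-[(E)-[4-methoxy-2,6-bis(methoxymethoxy)phenyl]methylidene]-2-(trimethylsilyl)ethane-1-sulfonamide | C[Si](C)(C)CCS(=O)(=O)/N=C/c1c(OCOC)cc(OC)cc1OCOC
F6 | step 7 | (2R)-2-[4-methoxy-2,6-bis(methoxymethoxy)phenyl]-1-{[2-(trimethylsilyl)ethyl]sulfonyl}-2,3-dihydropyridin-4(1H)-one | COCOc1cc(OC)cc(OCOC)c1[C@H]1CC(=O)C=CN1S(=O)(=O)CC[Si](C)(C)C
F7 | step 7 | (2R)-2-[4-methoxy-2,6-bis(methoxymethoxy)phenyl]-1-{[2-(trimethylsilyl)ethyl]sulfonyl}-1,2,3,6-tetrahydropyridin-4-yl trifluoromethanesulfonate | COCOc1cc(OC)cc(OCOC)c1[C@H]1CC(OS(=O)(=O)C(F)(F)F)=CCN1S(=O)(=O)CC[Si](C)(C)C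
F8 | step 7 | (2R)-2-[4-methoxy-2,6-bis(methoxymethoxy)phenyl]-1-{[2-(trimethylsilyl)ethyl]sulfonyl}piperidine | COCOc1cc(OC)cc(OCOC)c1[C@H]1CCCCN1S(=O)(=O)CC[Si](C)(C)C
F9 | step 9 | tert-butyl (2R)-2-[3-(1-ethoxyethenyl)-4-methoxy-2,6-bis(methoxymethoxy)phenyl]piperidine-1-carboxylate | COCOc1cc(OC)c(C(=C)OCC)c(OCOC)c1[C@H]1CCCCN1C(=O)OC(C)(C)C
F10 | step 11 | tert-butyl (2R)-2-[2,6-dihydroxy-4-methoxy-3-(3-oxo-3-phenylpropanoyl)phenyl]piperidine-1-carboxylate | COc1cc(O)c([C@H]2CCCCN2C(=O)OC(C)(C)C)c(O)c1C(=O)CC(=O)c1ccccc1
F11 | step 11 | tert-butyl (2R)-2-(7-hydroxy-5-methoxy-4-oxo-2-phenyl-4H-chromen-8-yl)piperidine-1-carboxylate | COc1cc(O)c([C@H]2CCCCN2C(=O)OC(C)(C)C)c2oc(-c3ccccc3)cc(=O)c12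
A1 | alternative 1 | tert-butyl (2R)-2-[2-hydroxy-4-methoxy-6-(triisopropylsilyloxy)phenyl]piperidine-1-carboxylate | COc1cc(O)c([C@H]2CCCCN2C(=O)OC(C)(C)C)c(O[Si](C(C)C)(C(C)C)C(C)C)c1
A2 | alternative 1 | 3-methoxycyclobut-2-en-1-one | COC1=CC(=O)C1
A3 | alternative 1 | tert-butyl (2R)-2-{[tri(propan-2-yl)silyl]oxyethynyl}piperidine-1-carboxylate | CC(C)[Si](OC#C[C@H]1CCCCN1C(=O)OC(C)(C)C)(C(C)C)C(C)C
A4 | alternative 1 | (2R)-piperidine-2-carboxylic acid | OC(=O)[C@H]1CCCCN1
A5 | alternative 2 | (2R)-2-[4-methoxy-2,6-bis(methoxymethoxy)phenyl]piperidine | COCOc1cc(OC)cc(OCOC)c1[C@H]1CCCCN1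
A6 | alternative 2 | 5-chloro-1-[4-methoxy-2,6-bis(methoxymethoxy)phenyl]pentan-1-one | COCOc1cc(OC)cc(OCOC)c1C(=O)CCCCCl
A7 | alternative 3 | tert-butyl (2R)-2-[4-methoxy-2,6-bis(methoxymethoxy)phenyl]-3,6-dihydropyridine-1(2H)-carboxylate | COCOc1cc(OC)cc(OCOC)c1[C@H]1CC=CCN1C(=O)OC(C)(C)C
A8 | alternative 3 | tert-butyl N-[(1R)-1-[4-methoxy-2,6-bis(methoxymethoxy)phenyl]but-3-en-1-yl]-N-(prop-2-en-1-yl)carbamate | COCOc1cc(OC)cc(OCOC)c1[C@@H](CC=C)N(CC=C)C(=O)OC(C)(C)C
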